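**Plan**

- Cuts: (a) the C(sp3)–C(sp2) bond between the linker CH2 and C3 (the α-carbon) of the butenolide (ring B), giving a C11 primary alkylzinc of ring A and a C29 α-bromo-γ-ylidenebutenolide polyene; (b) the exocyclic C5=C bond of ring B (silyloxyfuran aldol–elimination); (c) the C11'=C12' polyene bond (Wittig, C15 + C10); (d) the bond from ring C to C7' (Stille).
- Forward order: ring A is made as alkyl iodide 15 (fragment 1); ring C triflate → C15 phosphonium salt → C25 polyenal → ring B closed onto the chain as bromobutenolide 30 (fragment 2); the two fragments are then joined and desilylated.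
- What makes the union possible: C3 of ring B is an sp2 carbon α to the lactone carbonyl, so its C–Br bond is an activated alkenyl halide. Its partner is a primary carbon whose nearest stereocentre is C6' of ring A, two atoms away, and the heptaene and enol lactone are spectators toward an alkylzinc.
- Stereochemistry: the ring A carbinol comes from Shi epoxidation of a silyl dienol ether; the second ring A centre from a trans-selective Luche reduction followed by suprafacial Johnson–Claisen transfer; the ring C carbinol from (4R,6R)-actinol. E double bonds come from stereoretentive couplings and iodine equilibration, the 5Z ylidene from thermodynamic control.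

Key step: step 17

Remark: compounds 16, 19, 24 and 27 are taken as purchasable building blocks. TBS = tert-butyldimethylsilyl, TIPS = triisopropylsilyl.

**Fragment 1 (ring A)**

Step 1
Reactants: 1 2-methylpropanal; 2 pent-1-en-3-one
Product: 5 2,4,4-trimethylcyclohex-2-en-1-one, via Michael adduct 3 (not isolated), via aldol 4 (not isolated)
Conditions: H2SO4 (cat.), toluene, 45 °C then reflux (Dean–Stark)
Reagents that add atoms: none
Why: Acid-catalysed Michael addition followed by intramolecular aldol condensation (Robinson-type annulation) should give a single enone, because the aldehyde of the adduct has no α-hydrogen and only the ethyl ketone CH2 can close the six-membered ring.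

Step 2
Reactants: 5 2,4,4-trimethylcyclohex-2-en-1-one
Product: 6 tert-butyldimethyl[(4,4,6-trimethylcyclohexa-1,5-dien-1-yl)oxy]silane
Conditions: TBSOTf, Et3N, CH2Cl2, 0 °C
Reagents that add atoms: tert-butyldimethylsilyl trifluoromethanesulfonate, CC(C)(C)[Si](C)(C)OS(=O)(=O)C(F)(F)F
Why: Soft enolisation (silyl triflate and amine) can only go toward C6 because the γ-carbon C4 is quaternary, so the cross-conjugated 2-silyloxy diene should form alone.

Step 3
Reactants: 6 silyl dienol ether
Product: 8 (6R)-6-hydroxy-2,4,4-trimethylcyclohex-2-en-1-one, via silyloxy epoxide 7 (not isolated)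
Conditions: 1,2:4,5-di-O-isopropylidene-β-D-erythro-2,3-hexodiulo-2,6-pyranose (Shi ketone, 30 mol %), KHSO5 (as 2KHSO5·KHSO4·K2SO4), aq. K2CO3 buffer (pH ca. 10.5), Bu4NHSO4 (cat.), MeCN–CH2(OMe)2, 0 °C; then AcOH–THF–H2O, 0 °C
Reagents that add atoms: potassium peroxymonosulfate, [K+].[O-]S(=O)(=O)OO
Why: Shi asymmetric epoxidation of a silyl enol ether (an asymmetric Rubottom-type α'-hydroxylation) should take the electron-rich enol ether double bond in preference to the hindered C2=C3 bond, the spiro transition state of the D-fructose-derived dioxirane setting C6 as R in the sense known for 1-substituted cyclohexenes, and mild acid opens the silyloxy epoxide to the α'-hydroxy enone.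

Step 4
Reactants: 8 (6R)-6-hydroxy-2,4,4-trimethylcyclohex-2-en-1-one
Product: 9 (6R)-6-(TBS-oxy)-2,4,4-trimethylcyclohex-2-en-1-one
Conditions: TBSCl, imidazole, DMF, 0 °C to rt
Reagents that add atoms: tert-butyldimethylsilyl chloride, CC(C)(C)[Si](C)(C)Cl
Why: Imidazole-promoted silylation of a secondary alcohol is too mild to enolise the α-oxygenated ketone, so C6 should keep its configuration.

Step 5
Reactants: 9 (6R)-6-(TBS-oxy)-2,4,4-trimethylcyclohex-2-en-1-one
Product: 10 (1R,6R)-6-(TBS-oxy)-2,4,4-trimethylcyclohex-2-en-1-ol (trans)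
Conditions: NaBH4, CeCl3·7H2O, MeOH, −78 °C
Reagents that add atoms: none
Why: In this Luche 1,2-reduction the C6 silyloxy group is held equatorial by the syn-axial C4 methyl group, and axial hydride delivery to the half-chair should give the equatorial, trans allylic alcohol with C1 as R.

Step 6
Reactants: 10 (1R,6R)-6-(TBS-oxy)-2,4,4-trimethylcyclohex-2-en-1-ol
Product: 13 ethyl 2-[(1R,4R)-4-(TBS-oxy)-2,6,6-trimethylcyclohex-2-en-1-yl]acetate, via mixed orthoester 11 (not isolated), via ketene acetal 12 (not isolated)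
Conditions: MeC(OEt)3 (excess), EtCO2H (cat.), 140 °C, EtOH distilled off
Reagents that add atoms: triethyl orthoacetate, CC(OCC)(OCC)OCC
Why: In the Johnson–Claisen rearrangement the suprafacial chair-like [3,3] shift delivers the CH2CO2Et group to C3 of 10 (next to the gem-dimethyl carbon) on the face that the C1–O bond leaves, that is trans to the silyloxy group, which sets the second ring A stereocentre and moves the double bond to its final place.

Step 7
Reactants: 13 ethyl ester
Product: 14 2-[(1R,4R)-4-(TBS-oxy)-2,6,6-trimethylcyclohex-2-en-1-yl]ethan-1-ol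
Conditions: LiAlH4, Et2O, 0 °C
Reagents that add atoms: none
Why: Hydride reduction of the ester to the primary alcohol leaves the silyl ether and the trisubstituted alkene untouched.

Step 8
Reactants: 14 primary alcohol
Product: 15 tert-butyl{[(1R,4R)-4-(2-iodoethyl)-3,5,5-trimethylcyclohex-2-en-1-yl]oxy}dimethylsilane
Conditions: I2, PPh3, imidazole, CH2Cl2, 0 °C to rt
Reagents that add atoms: iodine, [I][I]
Why: Appel-type iodination (Garegg–Samuelsson conditions) activates the alcohol with the iodophosphonium reagent and displaces it by iodide in an SN2 step at the unhindered primary carbon, sparing the allylic silyl ether.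

**Fragment 2 (ring C, polyene, ring B)**

Step 9
Reactants: 16 (4R,6R)-4-hydroxy-2,2,6-trimethylcyclohexan-1-one (actinol)
Product: 17 (4R,6R)-4-(TBS-oxy)-2,2,6-trimethylcyclohexan-1-one
Conditions: TBSCl, imidazole, DMF, rt
Reagents that add atoms: tert-butyldimethylsilyl chloride, CC(C)(C)[Si](C)(C)Cl
Why: Standard silylation of the secondary alcohol, which carries the ring C carbinol configuration of the target from the chiral pool.

Step 10
Reactants: 17 silylated actinol
Product: 18 (4R)-4-(TBS-oxy)-2,6,6-trimethylcyclohex-1-en-1-yl trifluoromethanesulfonate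
Conditions: LiN(iPr)2, THF, −78 to 0 °C; PhNTf2, 0 °C to rt
Reagents that add atoms: N-phenylbis(trifluoromethanesulfonimide), O=S(=O)(N(c1ccccc1)S(=O)(=O)C(F)(F)F)C(F)(F)F
Why: Enolate O-triflation can only go toward C6 because C2 is quaternary, so a single tetrasubstituted enol triflate should form, the C6 centre becoming the ring C double bond while C4 is untouched.

Step 11
Reactants: 19 (2E)-3-methylpent-2-en-4-yn-1-ol
Product: 20 (2E,4E)-3-methyl-5-(tributylstannyl)penta-2,4-dien-1-ol
Conditions: Bu3SnH, Pd(PPh3)2Cl2 (2 mol %), THF, 0 °C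
Reagents that add atoms: tributyltin hydride, CCCC[SnH](CCCC)CCCC
Why: Palladium-catalysed syn-hydrostannation of the terminal alkyne of the conjugated enyne should put tin on the terminal carbon and give the (E)-dienylstannane, the free hydroxyl being tolerated.

Step 12
Reactants: 18 enol triflate; 20 dienylstannane
Product: 21 (2E,4E)-5-[(4R)-4-(TBS-oxy)-2,6,6-trimethylcyclohex-1-en-1-yl]-3-methylpenta-2,4-dien-1-ol
Conditions: Pd2(dba)3 (2.5 mol %), AsPh3 (20 mol %), NMP, 60 °C
Reagents that add atoms: none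
Why: Stille coupling of an alkenyl triflate with an alkenylstannane retains both double-bond geometries, and the weakly donating AsPh3 ligand speeds transmetalation enough for the hindered tetrasubstituted triflate.

Step 13
Reactants: 21 C15 dienol
Product: 23 {(2E,4E)-5-[(4R)-4-(TBS-oxy)-2,6,6-trimethylcyclohex-1-en-1-yl]-3-methylpenta-2,4-dien-1-yl}triphenylphosphonium bromide, via allylic bromide 22 (not isolated)
Conditions: CBr4, PPh3 (1.1 equiv each), CH2Cl2, −20 °C; then PPh3 (1.2 equiv), rt
Reagents that add atoms: triphenylphosphine, c1ccc(cc1)P(c1ccccc1)c1ccccc1; carbon tetrabromide, BrC(Br)(Br)Br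
Why: Appel bromination of the primary allylic alcohol and SN2 quaternisation of PPh3 at the primary carbon should give the conjugated C15 salt under neutral conditions that spare the silyl ether.

Step 14
Reactants: 23 C15 phosphonium bromide; 24 (2E,4E,6E)-2,7-dimethylocta-2,4,6-trienedial
Product: 26 (2E,4E,6E,8E,10E,12E)-13-[(4R)-4-(TBS-oxy)-2,6,6-trimethylcyclohex-1-en-1-yl]-2,7,11-trimethyltrideca-2,4,6,8,10,12-hexaenal, via phosphorus ylide 25 (not isolated)
Conditions: NaOMe, MeOH–CH2Cl2, 0 °C to rt, 24 in threefold excess; then I2 (cat.), CH2Cl2–hexane, rt, daylight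
Reagents that add atoms: none
Why: In this Wittig olefination with a semi-stabilised allylic ylide the excess of the symmetrical dial limits reaction to one aldehyde group, and iodine-catalysed equilibration should bring the new C11'=C12' bond to the E configuration.

Step 15
Reactants: 27 3-bromofuran-2(5H)-one
Product: 28 [(3-bromofuran-2-yl)oxy]triisopropylsilane
Conditions: TIPSOTf, Et3N, CH2Cl2, 0 °C
Reagents that add atoms: triisopropylsilyl trifluoromethanesulfonate, CC(C)[Si](C(C)C)(C(C)C)OS(=O)(=O)C(F)(F)F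
Why: Soft enolisation at C5 and O-silylation of the butenolide dienolate give the aromatic 2-silyloxyfuran.

Step 16
Reactants: 26 C25 polyenal; 28 silyloxyfuran
Product: 30 (5Z)-3-bromo-5-{(2E,4E,6E,8E,10E,12E)-13-[(4R)-4-(TBS-oxy)-2,6,6-trimethylcyclohex-1-en-1-yl]-2,7,11-trimethyltrideca-2,4,6,8,10,12-hexaen-1-ylidene}furan-2(5H)-one, via silyl aldol 29 (not isolated)
Conditions: TIPSOTf (10 mol %), CH2Cl2, −78 °C; then DBU, −78 °C to rt; then I2 (cat.), CH2Cl2, rt, daylight
Reagents that add atoms: none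
Why: Vinylogous Mukaiyama aldol addition through furan C5 (C3 is blocked by bromine) is followed by base-induced E1cB loss of silanolate, and under thermodynamic control the ylidene should settle as the Z isomer, with the chain cis to the ring oxygen and away from C4–H.

**Union and end game**

Step 17
Reactants: 15 ring A iodide; 30 bromobutenolide polyene
Product: 32 (5Z)-3-{2-[(1R,4R)-4-(TBS-oxy)-2,6,6-trimethylcyclohex-2-en-1-yl]ethyl}-5-{(2E,4E,6E,8E,10E,12E)-13-[(4R)-4-(TBS-oxy)-2,6,6-trimethylcyclohex-1-en-1-yl]-2,7,11-trimethyltrideca-2,4,6,8,10,12-hexaen-1-ylidene}furan-2(5H)-one, via alkylzinc iodide 31 (not isolated)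
Conditions: Zn dust (activated), LiCl, THF, 40 °C; then 30, Pd(dppf)Cl2 (5 mol %), THF–NMP, 25 °C, dark
Reagents that add atoms: none
Why: Negishi alkyl–alkenyl cross-coupling: LiCl-assisted insertion of zinc into the primary C–I bond gives 31, zerovalent palladium adds oxidatively into the C3–Br bond of ring B, the alkyl group passes from zinc to palladium, and reductive elimination forms the C(sp3)–C(sp2) bond between the linker CH2 and C3. The closest known reaction type is the palladium-catalysed coupling of primary alkylzinc halides with α-halo enones, α-halo acrylates and α-bromobutenolides. No ring is closed and no stereocentre is created; the three existing stereocentres lie at least two atoms from either reacting carbon, and the zinc-bearing carbon is primary, so nothing can epimerise. The step needs chemoselectivity for the C3–Br bond over the heptaene, the enol lactone and the silyl ethers, which the α-carbonyl activation of that bond and the low nucleophilicity of the organozinc toward the lactone at 25 °C should secure. It also needs reductive elimination to outrun β-hydride elimination, which the wide bite angle of dppf favours, and retention of the 5Z and all-E geometry, which neutral conditions, room temperature and exclusion of light should preserve.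

Step 18
Reactants: 32 bis-silyl ether
Product: 33 target, (5Z)-3-{2-[(1R,4R)-4-hydroxy-2,6,6-trimethylcyclohex-2-en-1-yl]ethyl}-5-{(2E,4E,6E,8E,10E,12E)-13-[(4R)-4-hydroxy-2,6,6-trimethylcyclohex-1-en-1-yl]-2,7,11-trimethyltrideca-2,4,6,8,10,12-hexaen-1-ylidene}furan-2(5H)-one
Conditions: HF·pyridine, pyridine, THF, 0 °C to rt, dark
Reagents that add atoms: none
Why: Fluoride-mediated cleavage of both secondary silyl ethers with pyridine-buffered HF should spare the acid-sensitive allylic alcohol of ring A, the enol lactone and the polyene.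

**Compound list**

1 | 2-methylpropanal | CC(C)C=O | starting material
2 | pent-1-en-3-one | CCC(=O)C=C | starting material
3 | 2,2-dimethyl-5-oxoheptanal | CCC(=O)CCC(C)(C)C=O | intermediate
4 | 3-hydroxy-2,4,4-trimethylcyclohexan-1-one (racemic diastereomer mixture) | CC1C(O)C(C)(C)CCC1=O | intermediate
5 | 2,4,4-trimethylcyclohex-2-en-1-one | CC1=CC(C)(C)CCC1=O | intermediate
6 | tert-butyldimethyl[(4,4,6-trimethylcyclohexa-1,5-dien-1-yl)oxy]silane | CC1=CC(C)(C)CC=C1O[Si](C)(C)C(C)(C)C | intermediate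
7 | tert-butyldimethyl{[(1R,6R)-2,4,4-trimethyl-7-oxabicyclo[4.1.0]hept-2-en-1-yl]oxy}silane | CC1=CC(C)(C)C[C@H]2O[C@@]12O[Si](C)(C)C(C)(C)C | intermediate
8 | (6R)-6-hydroxy-2,4,4-trimethylcyclohex-2-en-1-one | CC1=CC(C)(C)C[C@@H](O)C1=O | intermediate
9 | (6R)-6-(TBS-oxy)-2,4,4-trimethylcyclohex-2-en-1-one | CC1=CC(C)(C)C[C@@H](O[Si](C)(C)C(C)(C)C)C1=O | intermediate
10 | (1R,6R)-6-(TBS-oxy)-2,4,4-trimethylcyclohex-2-en-1-ol | CC1=CC(C)(C)C[C@@H](O[Si](C)(C)C(C)(C)C)[C@@H]1O | intermediate
11 | mixed orthoester of 10 (1,1-diethoxyethyl ether at O1, configuration as in 10) | CC1=CC(C)(C)C[C@@H](O[Si](C)(C)C(C)(C)C)[C@@H]1OC(C)(OCC)OCC | intermediate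
12 | ketene acetal of 10 (1-ethoxyvinyl ether at O1, configuration as in 10) | CC1=CC(C)(C)C[C@@H](O[Si](C)(C)C(C)(C)C)[C@@H]1OC(=C)OCC | intermediate
13 | ethyl 2-[(1R,4R)-4-(TBS-oxy)-2,6,6-trimethylcyclohex-2-en-1-yl]acetate | CC1=C[C@H](O[Si](C)(C)C(C)(C)C)CC(C)(C)[C@H]1CC(=O)OCC | intermediate
14 | 2-[(1R,4R)-4-(TBS-oxy)-2,6,6-trimethylcyclohex-2-en-1-yl]ethan-1-ol | CC1=C[C@H](O[Si](C)(C)C(C)(C)C)CC(C)(C)[C@H]1CCO | intermediate
15 | tert-butyl{[(1R,4R)-4-(2-iodoethyl)-3,5,5-trimethylcyclohex-2-en-1-yl]oxy}dimethylsilane | CC1=C[C@H](O[Si](C)(C)C(C)(C)C)CC(C)(C)[C@H]1CCI | intermediate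
16 | (4R,6R)-4-hydroxy-2,2,6-trimethylcyclohexan-1-one (actinol) | O=C1[C@H](C)C[C@@H](O)CC1(C)C | starting material
17 | (4R,6R)-4-(TBS-oxy)-2,2,6-trimethylcyclohexan-1-one | O=C1[C@H](C)C[C@@H](O[Si](C)(C)C(C)(C)C)CC1(C)C | intermediate
18 | (4R)-4-(TBS-oxy)-2,6,6-trimethylcyclohex-1-en-1-yl trifluoromethanesulfonate | FC(F)(F)S(=O)(=O)OC1=C(C)C[C@@H](O[Si](C)(C)C(C)(C)C)CC1(C)C | intermediate
19 | (2E)-3-methylpent-2-en-4-yn-1-ol | C#C/C(C)=C/CO | starting material
20 | (2E,4E)-3-methyl-5-(tributylstannyl)penta-2,4-dien-1-ol | CCCC[Sn](CCCC)(CCCC)/C=C/C(C)=C/CO | intermediate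
21 | (2E,4E)-5-[(4R)-4-(TBS-oxy)-2,6,6-trimethylcyclohex-1-en-1-yl]-3-methylpenta-2,4-dien-1-ol | OC/C=C(C)/C=C/C1=C(C)C[C@@H](O[Si](C)(C)C(C)(C)C)CC1(C)C | intermediate
22 | tert-butyl{[(1R)-4-[(1E,3E)-5-bromo-3-methylpenta-1,3-dien-1-yl]-3,5,5-trimethylcyclohex-3-en-1-yl]oxy}dimethylsilane | BrC/C=C(C)/C=C/C1=C(C)C[C@@H](O[Si](C)(C)C(C)(C)C)CC1(C)C | intermediate
23 | {(2E,4E)-5-[(4R)-4-(TBS-oxy)-2,6,6-trimethylcyclohex-1-en-1-yl]-3-methylpenta-2,4-dien-1-yl}triphenylphosphonium bromide | [Br-].c1ccc(cc1)[P+](C/C=C(C)/C=C/C1=C(C)C[C@@H](O[Si](C)(C)C(C)(C)C)CC1(C)C)(c1ccccc1)c1ccccc1 | intermediate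
24 | (2E,4E,6E)-2,7-dimethylocta-2,4,6-trienedial | O=C/C(C)=C/C=C/C=C(C)/C=O | starting material
25 | ylide of 23 (deprotonated at the P-bound CH2) | c1ccc(cc1)[P+]([CH-]/C=C(C)/C=C/C1=C(C)C[C@@H](O[Si](C)(C)C(C)(C)C)CC1(C)C)(c1ccccc1)c1ccccc1 | intermediate
26 | (2E,4E,6E,8E,10E,12E)-13-[(4R)-4-(TBS-oxy)-2,6,6-trimethylcyclohex-1-en-1-yl]-2,7,11-trimethyltrideca-2,4,6,8,10,12-hexaenal | O=C/C(C)=C/C=C/C=C(C)/C=C/C=C(C)/C=C/C1=C(C)C[C@@H](O[Si](C)(C)C(C)(C)C)CC1(C)C | intermediate
27 | 3-bromofuran-2(5H)-one | O=C1OCC=C1Br | starting material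
28 | [(3-bromofuran-2-yl)oxy]triisopropylsilane | CC(C)[Si](C(C)C)(C(C)C)Oc1occc1Br | intermediate
29 | 3-bromo-5-{(2E,4E,6E,8E,10E,12E)-13-[(4R)-4-(TBS-oxy)-2,6,6-trimethylcyclohex-1-en-1-yl]-2,7,11-trimethyl-1-(TIPS-oxy)trideca-2,4,6,8,10,12-hexaen-1-yl}furan-2(5H)-one (diastereomer mixture at C5 and C1 of the chain) | O=C1OC(C=C1Br)C(O[Si](C(C)C)(C(C)C)C(C)C)/C(C)=C/C=C/C=C(C)/C=C/C=C(C)/C=C/C1=C(C)C[C@@H](O[Si](C)(C)C(C)(C)C)CC1(C)C | intermediate
30 | (5Z)-3-bromo-5-{(2E,4E,6E,8E,10E,12E)-13-[(4R)-4-(TBS-oxy)-2,6,6-trimethylcyclohex-1-en-1-yl]-2,7,11-trimethyltrideca-2,4,6,8,10,12-hexaen-1-ylidene}furan-2(5H)-one | BrC1=C/C(=C/C(C)=C/C=C/C=C(C)/C=C/C=C(C)/C=C/C2=C(C)C[C@@H](O[Si](C)(C)C(C)(C)C)CC2(C)C)OC1=O | intermediate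
31 | {2-[(1R,4R)-4-(TBS-oxy)-2,6,6-trimethylcyclohex-2-en-1-yl]ethyl}zinc iodide | CC1=C[C@H](O[Si](C)(C)C(C)(C)C)CC(C)(C)[C@H]1CC[Zn]I | intermediate
32 | bis-TBS ether of the target (both hydroxyl groups silylated) | CC1=C[C@H](O[Si](C)(C)C(C)(C)C)CC(C)(C)[C@H]1CCC1=C/C(=C/C(C)=C/C=C/C=C(C)/C=C/C=C(C)/C=C/C2=C(C)C[C@@H](O[Si](C)(C)C(C)(C)C)CC2(C)C)OC1=O | intermediate
33 | (5Z)-3-{2-[(1R,4R)-4-hydroxy-2,6,6-trimethylcyclohex-2-en-1-yl]ethyl}-5-{(2E,4E,6E,8E,10E,12E)-13-[(4R)-4-hydroxy-2,6,6-trimethylcyclohex-1-en-1-yl]-2,7,11-trimethyltrideca-2,4,6,8,10,12-hexaen-1-ylidene}furan-2(5H)-one | CC1=C[C@H](O)CC(C)(C)[C@H]1CCC1=C/C(=C/C(C)=C/C=C/C=C(C)/C=C/C=C(C)/C=C/C2=C(C)C[C@@H](O)CC2(C)C)OC1=O | target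

**Step count and risks**

Total steps: 18. Longest linear sequence: 10 steps (steps 1 to 8, then 17 and 18).

Step 17. What may go wrong: oxidative addition into the polyenyl bromide may be slow, or the heptaene and the ylidene may isomerise or decompose under palladium, so that protodezincation of the alkylzinc takes over. Fallback, from 31 (made from 15) and 27, back at 32: the union is moved to the start of the chain, where the electrophile is robust. Negishi coupling of 31 with 27 under the same catalyst should give 3-{2-[(1R,4R)-4-(TBS-oxy)-2,6,6-trimethylcyclohex-2-en-1-yl]ethyl}furan-2(5H)-one F1. O-silylation (TIPSOTf, Et3N) turns it into the 2-silyloxyfuran F2. Vinylogous Mukaiyama aldol addition of F2 to aldehyde 26 gives the silyl aldol F3 (not isolated), and DBU elimination with iodine equilibration delivers 32.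

Step 16. What may go wrong: Lewis-acid activation of the long, weakly electrophilic heptaenal may lead to polyene cation side reactions, low conversion or poor control of the ylidene geometry. Fallback, from 24 and 28, back at 30: the aldol–elimination is run on the short, more electrophilic dial 24 (threefold excess) with 28. This gives first the silyl aldol (2E,4E,6E)-8-(4-bromo-5-oxo-2,5-dihydrofuran-2-yl)-2,7-dimethyl-8-(TIPS-oxy)octa-2,4,6-trienal F4 (not isolated) and then, after DBU, (2E,4E,6E)-8-[(2Z)-4-bromo-5-oxofuran-2(5H)-ylidene]-2,7-dimethylocta-2,4,6-trienal F5. Wittig reaction of F5 with ylide 25 (pre-formed from 23 with NaN(SiMe3)2 in THF at −78 °C, so that no alkoxide meets the enol lactone) and iodine equilibration should give 30.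

Step 3. What may go wrong: the facial selectivity of the epoxidation may be poor, or the dioxirane may attack the other double bond of the diene. Fallback, from 5, back at 8: Mn(OAc)3-mediated α'-acetoxylation of 5 (benzene, reflux) gives racemic 6-acetoxy-2,4,4-trimethylcyclohex-2-en-1-one F6. Lipase-catalysed hydrolysis as a kinetic resolution, with the enzyme selected by screening for cleavage of the R ester, should release 8 and leave the S ester behind.

**Further compounds**

F1 | step 17 | 3-{2-[(1R,4R)-4-(TBS-oxy)-2,6,6-trimethylcyclohex-2-en-1-yl]ethyl}furan-2(5H)-one | CC1=C[C@H](O[Si](C)(C)C(C)(C)C)CC(C)(C)[C@H]1CCC1=CCOC1=O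
F2 | step 17 | tert-butyldimethyl{[(1R,4R)-3,5,5-trimethyl-4-{2-[2-(TIPS-oxy)furan-3-yl]ethyl}cyclohex-2-en-1-yl]oxy}silane | CC1=C[C@H](O[Si](C)(C)C(C)(C)C)CC(C)(C)[C@H]1CCc1ccoc1O[Si](C(C)C)(C(C)C)C(C)C
F3 | step 17 | silyl aldol of F2 and 26 (TIPS ether at C1 of the chain, diastereomer mixture) | CC1=C[C@H](O[Si](C)(C)C(C)(C)C)CC(C)(C)[C@H]1CCC1=CC(OC1=O)C(O[Si](C(C)C)(C(C)C)C(C)C)/C(C)=C/C=C/C=C(C)/C=C/C=C(C)/C=C/C1=C(C)C[C@@H](O[Si](C)(C)C(C)(C)C)CC1(C)C
F4 | step 16 | (2E,4E,6E)-8-(4-bromo-5-oxo-2,5-dihydrofuran-2-yl)-2,7-dimethyl-8-(TIPS-oxy)octa-2,4,6-trienal (diastereomer mixture) | O=C/C(C)=C/C=C/C=C(C)/C(O[Si](C(C)C)(C(C)C)C(C)C)C1OC(=O)C(Br)=C1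
F5 | step 16 | (2E,4E,6E)-8-[(2Z)-4-bromo-5-oxofuran-2(5H)-ylidene]-2,7-dimethylocta-2,4,6-trienal | BrC1=C/C(=C/C(C)=C/C=C/C=C(C)/C=O)OC1=O
F6 | step 3 | racemic 6-acetoxy-2,4,4-trimethylcyclohex-2-en-1-one | CC1=CC(C)(C)CC(OC(C)=O)C1=O
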